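**Retrosynthetic overview**
1. Guidongnin C ⇐ exo-face hydrogenation (sets C16) and debenzylation of the 16-methylene-15-ketone 21 ⇐ α-methylenation of pentacyclic ketone 20.
2. 20 ⇐ enal 19 in one carbene-catalysed cascade: the enal β-carbon C13 (as homoenolate) bonds to C14, the β-carbon of the α-methylene lactone, then C8 is acylated by C15. Rings C and D form together.
3. 19 ⇐ allylic bromide 14 + (E)-hex-3-enal (indium allylation makes C9–C11 and sets C9/C11), then ozonolysis/Wittig.
4. 14 ⇐ aldehyde 9 + methyl 2-(bromomethyl)acrylate (quaternary C10), reduction/lactonization (δ-lactone), allylic bromination.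
5. 9 ⇐ butenolide 7 ⇐ desymmetrized meso anhydride 1. Ring A is bought; ring order: γ-lactone, δ-lactone, then C and D.

Assumption: quinine gives the (1S,2R) hemiester 2 in step 1; if the sense of induction is the opposite, quinidine is used instead.

Note: locants C1–C20 in later names are those of the target skeleton (C4 = methyl-bearing quaternary carbon, C10 = spiro carbon, C6/C19 = γ-lactone C=O/OCH2, C7/C20 = δ-lactone C=O/OCH2, C15 = ketone, C11 = carbinol).

**Step 1**
Reactants: 1 cis-cyclohexane-1,2-dicarboxylic anhydride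
Product: 2 (1S,2R)-2-(methoxycarbonyl)cyclohexane-1-carboxylic acid
Conditions: quinine (1.1 equiv), MeOH (3 equiv), toluene/CCl4, −55 °C
Reagents that add atoms: methanol, CO
Why: Alkaloid-mediated desymmetrizing methanolysis of the meso anhydride differentiates the enantiotopic carbonyls and fixes the future C4 and C5 in high ee.

**Step 2**
Reactants: 2 (1S,2R)-2-(methoxycarbonyl)cyclohexane-1-carboxylic acid
Product: 3 (1S,2R)-2-(methoxycarbonyl)-2-methylcyclohexane-1-carboxylic acid
Conditions: LDA (2.2 equiv), THF, −78 to −20 °C; MeI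
Reagents that add atoms: iodomethane, CI
Why: Ester-enolate alkylation of the carboxylate dianion, where MeI attacks anti to the neighbouring carboxylate, creates quaternary C4 (R) with the two carboxyl carbons cis.

**Step 3**
Reactants: 3 (1S,2R)-2-(methoxycarbonyl)-2-methylcyclohexane-1-carboxylic acid
Product: 5 (3aR,7aS)-3a-methylhexahydro-2-benzofuran-1(3H)-one, via hydroxy acid 4 (not isolated)
Conditions: LiBEt3H, THF, 0 °C to rt; then 2 M HCl, rt
Reagents that add atoms: none
Why: Chemoselective hydride reduction of the ester beside the carboxylate, then acid-catalysed lactonization of the cis hydroxy acid, gives the γ-lactone (C6/C19) without touching C4.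

**Step 4**
Reactants: 5 (3aR,7aS)-3a-methylhexahydro-2-benzofuran-1(3H)-one
Product: 7 (3aR)-3a-methyl-3a,4,5,6-tetrahydro-2-benzofuran-1(3H)-one, via selenide 6 (not isolated)
Conditions: LDA, THF, −78 °C; PhSeBr; then 30% H2O2, pyridine, CH2Cl2, 0 °C to rt
Reagents that add atoms: none
Why: α-Selenenylation of the lactone enolate and selenoxide syn-elimination, which can only go toward C10 because C4 is quaternary, give the conjugated butenolide.

**Step 5**
Reactants: 7 (3aR)-3a-methyl-3a,4,5,6-tetrahydro-2-benzofuran-1(3H)-one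
Product: 9 (3aR,7aS)-3a-methyl-1-oxooctahydro-2-benzofuran-7-carbaldehyde, via diethyl acetal 8 (not isolated)
Conditions: (EtO)2CHCO2H, 4CzIPN (2 mol %), Cs2CO3, DMSO, blue LED, rt; then 2 M HCl, THF, rt
Reagents that add atoms: 2,2-diethoxyacetic acid, CCOC(OCC)C(=O)O; water, O
Why: Photoredox decarboxylative Giese addition of the diethoxymethyl radical (a formyl-radical equivalent) to the β-carbon C10, then acetal hydrolysis; C5 reprotonates to the cis-fused lactone and the C10 epimer mixture is erased in step 6.

**Step 6**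
Reactants: 9 (3aR,7aS)-3a-methyl-1-oxooctahydro-2-benzofuran-7-carbaldehyde; 10 methyl 2-(bromomethyl)prop-2-enoate
Product: 11 methyl 2-{[(3aR,7R,7aR)-7-formyl-3a-methyl-1-oxooctahydro-2-benzofuran-7-yl]methyl}prop-2-enoate
Conditions: t-BuOK (1.05 equiv), THF, −78 °C; then 10, −78 to 0 °C
Reagents that add atoms: none
Why: C-alkylation of the α-branched aldehyde enolate (the aldehyde α-H is far more acidic than the lactone α-H) proceeds equatorially, anti to C6 on C5 and to the axial C19, so the new chain enters trans to C6 and quaternary C10 is R.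

**Step 7**
Reactants: 11 methyl 2-{[(3aR,7R,7aR)-7-formyl-3a-methyl-1-oxooctahydro-2-benzofuran-7-yl]methyl}prop-2-enoate
Product: 13 spiro α-methylene δ-lactone (4R,5R,10R), via hydroxy ester 12 (not isolated)
Conditions: NaBH4, MeOH, 0 °C; then CSA (cat.), toluene, 80 °C
Reagents that add atoms: none
Why: Aldehyde reduction followed by acid-catalysed lactonization; any lactone migration converges on the bis-lactone because only C20–OH reaches C7 in a six-membered ring.

**Step 8**
Reactants: 13 spiro α-methylene δ-lactone (4R,5R,10R)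
Product: 14 C14-bromomethyl C8=C9 unsaturated spiro δ-lactone (4R,5R,10R)
Conditions: NBS, AIBN (cat.), PhCF3, 80 °C
Reagents that add atoms: N-bromosuccinimide, O=C1CCC(=O)N1Br
Why: Wohl–Ziegler allylic bromination, in which H-abstraction at C9 gives an allyl radical that takes bromine at the primary terminus C14 with the alkene moving into conjugation.

**Step 9**
Reactants: 14 C14-bromomethyl C8=C9 unsaturated spiro δ-lactone (4R,5R,10R); 15 (3E)-hex-3-enal
Product: 16 (9S,11R)-homoallylic alcohol with regenerated C8=C14 methylene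
Conditions: In powder, THF/H2O 1:1, rt
Reagents that add atoms: none
Why: Indium-mediated Barbier allylation, in which C9 attacks the aldehyde γ-selectively through a chair transition state (the ring-fixed E-type allyl metal gives the anti adduct) on the face anti to the bulkier C5 branch of spiro C10, setting C9 (S) and C11 (R).

**Step 10**
Reactants: 16 (9S,11R)-homoallylic alcohol with regenerated C8=C14 methylene
Product: 17 11-O-benzyl ether of 16
Conditions: 2-benzyloxy-1-methylpyridinium triflate, MgO, PhCF3, 85 °C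
Reagents that add atoms: 2-benzyloxy-1-methylpyridinium trifluoromethanesulfonate, C[n+]1ccccc1OCc1ccccc1.[O-]S(=O)(=O)C(F)(F)F
Why: Neutral O-benzylation (Dudley reagent) keeps C11–OH from intercepting the acyl azolium in step 12 and avoids acid-catalysed lactone migration.

**Step 11**
Reactants: 17 11-O-benzyl ether of 16
Product: 19 (2E,5R)-enal (C15 aldehyde and C13=C16 alkene), via aldehyde 18 (not isolated)
Conditions: O3, CH2Cl2, −78 °C; PPh3; then Ph3P=CHCHO, toluene, 60 °C
Reagents that add atoms: (triphenylphosphoranylidene)acetaldehyde, O=CC=P(c1ccccc1)(c1ccccc1)c1ccccc1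
Why: Chemoselective ozonolysis of the electron-rich disubstituted alkene (the α-methylene lactone is electron-poor), then Wittig olefination with the stabilized formyl ylide, gives the (E)-enal.

**Step 12**
Reactants: 19 (2E,5R)-enal (C15 aldehyde and C13=C16 alkene)
Product: 20 11-O-benzyl-17-nor ketone (4R,5R,8S,9S,10R,11R,13S)
Conditions: 2-mesityl-6,7-dihydro-5H-pyrrolo[2,1-c][1,2,4]triazol-2-ium chloride (20 mol %), DBU (20 mol %), Mg(OtBu)2 (20 mol %), THF, 40 °C
Reagents that add atoms: none
Why: Proposed new method: the carbene converts the enal into its homoenolate, whose β-carbon C13 (normally electrophilic) adds 6-endo to C14, the electrophilic β-carbon of the α-methylene lactone, through a chair in which lactone-fused C10 is forced equatorial and the new C13 substituent is equatorial (C13 S); tautomerization to the acyl azolium and 5-exo Claisen-type C-acylation by the lactone enolate on the only reachable face of C8 then closes ring D (C8 S) and releases the carbene; the closest known reactions are NHC homoenolate Michael annulations of enals with Michael acceptors and acyl azolium acylations.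

**Step 13**
Reactants: 20 11-O-benzyl-17-nor ketone (4R,5R,8S,9S,10R,11R,13S)
Product: 21 11-O-benzyl-16-methylidene-15-ketone
Conditions: (CH2O)n, PhNHMe·CF3CO2H, THF, 65 °C
Reagents that add atoms: paraformaldehyde (formaldehyde), C=O
Why: Mannich-type α-methylenation occurs at C16, the only enolizable α-position of the C15 ketone.

**Step 14**
Reactants: 21 11-O-benzyl-16-methylidene-15-ketone
Product: 23 guidongnin C, via benzyl ether 22 (not isolated)
Conditions: H2 (1 atm), 10% Pd/C, EtOAc, rt
Reagents that add atoms: none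
Why: Heterogeneous hydrogenation delivers hydrogen to the exo face of the bicyclo[3.2.1]octane (anti to the C11–C12 bridge), placing the C16 methyl endo (16R) under neutral, non-epimerizing conditions, and hydrogenolysis removes the benzyl ether.

**Compound list**
1 | cis-cyclohexane-1,2-dicarboxylic anhydride (meso) | O=C1OC(=O)[C@@H]2CCCC[C@H]12 | starting material
2 | (1S,2R)-2-(methoxycarbonyl)cyclohexane-1-carboxylic acid | OC(=O)[C@H]1CCCC[C@H]1C(=O)OC | intermediate
3 | (1S,2R)-2-(methoxycarbonyl)-2-methylcyclohexane-1-carboxylic acid | OC(=O)[C@H]1CCCC[C@@]1(C)C(=O)OC | intermediate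
4 | (1S,2R)-2-(hydroxymethyl)-2-methylcyclohexane-1-carboxylic acid | OC(=O)[C@H]1CCCC[C@@]1(C)CO | intermediate
5 | (3aR,7aS)-3a-methylhexahydro-2-benzofuran-1(3H)-one | O=C1OC[C@]2(C)CCCC[C@H]12 | intermediate
6 | (3aS,7aR)-3a-methyl-7a-(phenylselanyl)hexahydro-2-benzofuran-1(3H)-one | O=C1OC[C@]2(C)CCCC[C@]12[Se]c1ccccc1 | intermediate
7 | (3aR)-3a-methyl-3a,4,5,6-tetrahydro-2-benzofuran-1(3H)-one | O=C1OC[C@]2(C)CCCC=C12 | intermediate
8 | (3aR,7aS)-7-(diethoxymethyl)-3a-methylhexahydro-2-benzofuran-1(3H)-one (C7 epimers) | CCOC(OCC)C1CCC[C@@]2(C)COC(=O)[C@H]21 | intermediate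
9 | (3aR,7aS)-3a-methyl-1-oxooctahydro-2-benzofuran-7-carbaldehyde (C7 epimers) | O=CC1CCC[C@@]2(C)COC(=O)[C@H]21 | intermediate
10 | methyl 2-(bromomethyl)prop-2-enoate | C=C(CBr)C(=O)OC | starting material
11 | methyl 2-{[(3aR,7R,7aR)-7-formyl-3a-methyl-1-oxooctahydro-2-benzofuran-7-yl]methyl}prop-2-enoate | C=C(C(=O)OC)C[C@@]1(CCC[C@@]2(C)COC(=O)[C@H]21)C=O | intermediate
12 | methyl 2-{[(3aR,7R,7aR)-7-(hydroxymethyl)-3a-methyl-1-oxooctahydro-2-benzofuran-7-yl]methyl}prop-2-enoate | C=C(C(=O)OC)C[C@@]1(CCC[C@@]2(C)COC(=O)[C@H]21)CO | intermediate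
13 | (3aR,7R,7aR)-3a-methyl-5'-methylidenehexahydro-1H-spiro[2-benzofuran-7,3'-oxane]-1,6'-dione (spiro α-methylene δ-lactone; 4R,5R,10R) | C=C1C[C@@]2(CCC[C@@]3(C)COC(=O)[C@H]32)COC1=O | intermediate
14 | (3aR,7R,7aR)-5'-(bromomethyl)-3a-methyl spiro[2-benzofuran-7,3'-(2'H-pyran)]-1,6'-dione with C8=C9 (4'=5') unsaturation (4R,5R,10R) | BrCC1=C[C@@]2(CCC[C@@]3(C)COC(=O)[C@H]32)COC1=O | intermediate
15 | (3E)-hex-3-enal | CC/C=C/CC=O | starting material
16 | (3aR,4'S,7R,7aR)-4'-[(1R,3E)-1-hydroxyhex-3-en-1-yl]-3a-methyl-5'-methylidenehexahydro-1H-spiro[2-benzofuran-7,3'-oxane]-1,6'-dione (9S,11R) | CC/C=C/C[C@@H](O)[C@@H]1C(=C)C(=O)OC[C@]12CCC[C@@]3(C)COC(=O)[C@H]32 | intermediate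
17 | 11-O-benzyl ether of 16: 4'-[(1R,3E)-1-(benzyloxy)hex-3-en-1-yl] analogue | CC/C=C/C[C@@H](OCc1ccccc1)[C@@H]1C(=C)C(=O)OC[C@]12CCC[C@@]3(C)COC(=O)[C@H]32 | intermediate
18 | (3R)-3-(benzyloxy)-3-[(3aR,4'S,7R,7aR)-3a-methyl-5'-methylidene-1,6'-dioxospiro-lactone-4'-yl]propanal (C13 aldehyde) | O=CC[C@@H](OCc1ccccc1)[C@@H]1C(=C)C(=O)OC[C@]12CCC[C@@]3(C)COC(=O)[C@H]32 | intermediate
19 | (2E,5R)-5-(benzyloxy)-5-[(3aR,4'S,7R,7aR)-3a-methyl-5'-methylidene-1,6'-dioxospiro-lactone-4'-yl]pent-2-enal | O=C/C=C/C[C@@H](OCc1ccccc1)[C@@H]1C(=C)C(=O)OC[C@]12CCC[C@@]3(C)COC(=O)[C@H]32 | intermediate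
20 | 11-O-benzyl-17-norguidongnin C (C16 = CH2; 4R,5R,8S,9S,10R,11R,13S) | C1C(=O)[C@]23C[C@H]1C[C@@H](OCc4ccccc4)[C@H]2[C@@]1(CCC[C@@]2(C)COC(=O)[C@H]21)COC3=O | intermediate
21 | 11-O-benzyl-16,17-didehydroguidongnin C (16-methylidene-15-ketone) | C=C1C(=O)[C@]23C[C@H]1C[C@@H](OCc4ccccc4)[C@H]2[C@@]1(CCC[C@@]2(C)COC(=O)[C@H]21)COC3=O | intermediate
22 | 11-O-benzylguidongnin C (16R) | C[C@H]1C(=O)[C@]23C[C@H]1C[C@@H](OCc4ccccc4)[C@H]2[C@@]1(CCC[C@@]2(C)COC(=O)[C@H]21)COC3=O | intermediate
23 | guidongnin C (4R,5R,8S,9S,10R,11R,13S,16R) | C[C@H]1C(=O)[C@]23C[C@H]1C[C@@H](O)[C@H]2[C@@]1(CCC[C@@]2(C)COC(=O)[C@H]21)COC3=O | target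

**Totals**
Total step count: 14. Longest linear sequence: 14 (compounds 10 and 15 are bought).

**Three steps most likely to fail**

Step 12 (carbene cascade). The homoenolate may be protonated instead of cyclizing, the lactone enolate may be quenched before it is acylated, or benzyl alcohol may be eliminated from the enal. The fallback sets out from 17. Ozonolysis with PPh3 work-up and Wittig reaction with methyl (triphenylphosphoranylidene)acetate give methyl (E)-enoate F1. SmI2/HMPA with one equivalent of t-BuOH in THF then reduces the enoate to its radical anion, whose β-carbon C13 couples to C14. The less hindered ester enolate is protonated first and the remaining samarium lactone enolate at C8 closes onto the methyl ester (Dieckmann). The route is rejoined at 20.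

Step 9 (indium allylation at the congested C9). Attack through C14 instead of C9, poor face selectivity next to the spiro centre, or migration of the lactone to O11 are possible. The fallback sets out from 14. Palladium-catalysed borylation with bis(pinacolato)diboron gives allyl pinacolboronate F2. Its allylboration of 15 under chiral phosphoric acid catalysis runs through a closed six-membered transition state, so the catalyst rather than the substrate alone controls the face. The route is rejoined at 16.

Step 6 (quaternary C10). O-alkylation of the aldehyde enolate or attack on the wrong face may compete. The fallback sets out from 9. Deliberate O-alkylation with 10 (Cs2CO3, DMF) gives allyl enol ether F3. Thermal Claisen rearrangement (toluene, 140 °C) transfers the allyl group to C10 suprafacially through a chair on the face anti to C6. The route is rejoined at 11.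

**Further compounds**
F1 | step 12 | methyl (2E,5R)-5-(benzyloxy)-5-[(3aR,4'S,7R,7aR)-3a-methyl-5'-methylidene-1,6'-dioxospiro-lactone-4'-yl]pent-2-enoate | COC(=O)/C=C/C[C@@H](OCc1ccccc1)[C@@H]1C(=C)C(=O)OC[C@]12CCC[C@@]3(C)COC(=O)[C@H]32
F2 | step 9 | C14-(4,4,5,5-tetramethyl-1,3,2-dioxaborolan-2-yl) analogue of 14 (allyl pinacolboronate) | CC1(C)OB(CC2=C[C@@]3(CCC[C@@]4(C)COC(=O)[C@H]43)COC2=O)OC1(C)C
F3 | step 6 | methyl 2-({[(3aR,7aR)-3a-methyl-1-oxohexahydro-2-benzofuran-7(1H)-ylidene]methoxy}methyl)prop-2-enoate | C=C(COC=C1CCC[C@@]2(C)COC(=O)[C@H]21)C(=O)OC
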